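The south run cannot have stopped for lack of substrate, because its target stays flat at a level below the whole substrate charge. The charges and readings of the earlier runs are set out below beside the asked flask.

in all of them: free catalyst 40 mM
- south: substrate 0.80 M; reagent 0.20 M; run made earlier
- north-east: substrate 0.80 M; reagent 0.30 M; run made earlier
- east: substrate 1.6 M; reagent 0.40 M; run made earlier
- flask: substrate 0.80 M; reagent 0.400 M; time 30 min

- south (time / min: target / %): 4.00: 25.8; 8.00: 25.4; 10.0: 25.1; 15.0: 24.8; 20.0: 25.4
- north-east (time / min: target / %): 1.50: 37.8; 5.00: 36.7; 8.00: 37.9; 12.0: 37.8; 20.0: 38.6
- east (time / min: target / %): 1.50: 26.5; 5.00: 25.5; 8.00: 24.3; 12.0: 27.8; 20.0: 24.0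

(scatter of a reading: 1 percentage point)

- what was read earlier has a scatter of 1 percentage point, one standard deviation
- a reading or a percentage of target counts all its forms, free or not
- the reaction counts as stopped when no species that holds the substrate changes by six tenths of a point or more over the second half of the time

- at 30 min, what has stopped the reaction, if anything has (all of the substrate has reacted / no working catalyst is left / it is still moving / the reagent has run out first)
- how much target there is at 30 min, in percent of the substrate charged

A useful quantity is the roof, the smaller of the reagent and substrate charges divided by the substrate charge; it is the target percentage reached if one reagent makes one target and the smaller charge, the limiting reagent, is used up. In the south row the roof is 25.0 %, and the readings average 25.3 %. In the north-east row more reagent lifts the roof to 37.5 %, and the readings follow at 37.8 %. In the east row both charges are doubled, so the roof returns to 25.0 %, and the readings average 25.6 %.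

The east run, read on its roof, gives 10.0 turns per catalyst charged, and the asked flask needs 10.0 to reach its roof. The north-east run, with the flask's substrate charge, was flat by 1.50 min, and the flask has 20.0 times that. The reckoning here therefore puts the flask on its roof, 50.0 %, with reagent the smaller charge.

The forecast gives "the reagent has run out first" and 50.3 %, which is 0.3 percentage points above this roof, on the ground “So target forms 1:1 with reagent, and the reagent limits every run.”

The flask gives "the reagent has run out first" and 50.0 % of target at 30.0 min, with 0 % of the reagent left and 16.2 % of the substrate charged standing as crystals, counted in that target.

    crystals ⇌ target, rate k1*(cs1 - [target]) while solid is left; crystals form when [target] > cs1 (solubility = 0.270 M, k = 0.740 s⁻¹)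
    substrate + reagent + free catalyst → target + free catalyst, rate k2*[substrate]*[reagent]*[free catalyst]/(1 + ([substrate]/sat2)) (1.90 M, k = 7.60 L² mol⁻² s⁻¹)
    2 free catalyst → spent catalyst (k = 0.180 L mol⁻¹ s⁻¹)

A neighbouring flask, charged with 1.0 M of reagent, has substrate as its smaller charge, so its roof is 100 %. It gives >99.9 % of target at 30.0 min. Its substrate stands at 0 %, and its reagent at 20.0 % of its own charge.

The runs are calculated for substances that don't exist, and the scatter is random.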